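**Retrosynthetic overview**
1. Target 19 ⇐ 18 (two O-benzyl groups off) ⇐ lactol 16 + 2,6-dimethoxyphenol 17: the C2–aryl bond comes from Friedel–Crafts arylation of the cyclic oxocarbenium ion, with C2 settling trans to C3.
2. 16 (pyran ring C) ⇐ phenol 14: the terminal diol is cleaved to an aldehyde that closes onto the phenol; C3 is C2 of L-threonate 5 (made from vitamin C).
3. 14 ⇐ aryl ketone 11 (C4 carbonyl oxygen removed) ⇐ key step: regiospecific Diels–Alder/aromatisation of ynone 7 with Brassard's diene 9, which builds ring A with OH, OMe and the phenethyl arm in place.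
4. 7 ⇐ alkyne 4 (ring D arm, from 1 + 2) + O-benzyl threonate 6.
5. Ring order: D and B are bought; A is formed by the [4+2] cycloaddition (step 5); C is closed last (steps 7–8).

Assumption: 1, 2, 5, 8 and 17 are purchased (5 is the commercial acetonide ester derived from L-ascorbic acid); Chan's diene and 2-(benzyloxy)-5-bromo-1,3-dimethoxybenzene, used only in fallbacks, are also purchased.

**Route**

Step 1
Reactants: 1 1-(benzyloxy)-3-(bromomethyl)benzene; 2 trimethyl(prop-1-yn-1-yl)silane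
Product: 4 1-(benzyloxy)-3-(but-3-yn-1-yl)benzene, via silylalkyne 3 (not isolated)
Conditions: 2, n-BuLi, THF, −78 °C; then 1, −78 → 0 °C; then K2CO3 (cat.), MeOH, 23 °C
Reagents that add atoms: none
Why: Propargylic lithiation of the silylpropyne and SN2 alkylation by the benzylic bromide, followed by protodesilylation in the same pot, gives the terminal alkyne.

Step 2
Reactants: 5 methyl (2R)-2-[(4S)-2,2-dimethyl-1,3-dioxolan-4-yl]-2-hydroxyacetate (methyl 3,4-O-isopropylidene-L-threonate)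
Product: 6 methyl (2R)-2-(benzyloxy)-2-[(4S)-2,2-dimethyl-1,3-dioxolan-4-yl]acetate
Conditions: BnBr, Ag2O, CH2Cl2, 23 °C, dark
Reagents that add atoms: benzyl bromide, BrCc1ccccc1
Why: Silver-oxide-mediated Williamson O-benzylation is non-basic, so the bought α-stereocentre (the future C3) is not epimerised.

Step 3
Reactants: 4 1-(benzyloxy)-3-(but-3-yn-1-yl)benzene; 6 methyl (2R)-2-(benzyloxy)-2-[(4S)-2,2-dimethyl-1,3-dioxolan-4-yl]acetate
Product: 7 (1R)-1-(benzyloxy)-6-[3-(benzyloxy)phenyl]-1-[(4S)-2,2-dimethyl-1,3-dioxolan-4-yl]hex-3-yn-2-one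
Conditions: 4, n-BuLi, THF, −78 °C; BF3·OEt2; then 6, −78 °C; aq NH4Cl
Reagents that add atoms: none
Why: BF3-mediated acylation of the lithium acetylide by the ester (Yamaguchi–Hirao ynone synthesis) stops at the ketone because the tetrahedral adduct survives at −78 °C, and the α-stereocentre is not touched.

Step 4
Reactants: 8 methyl (2E)-3-methoxybut-2-enoate
Product: 9 [(1,3-dimethoxybuta-1,3-dien-1-yl)oxy]trimethylsilane (Brassard's diene)
Conditions: LDA, THF, −78 °C; TMSCl; distil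
Reagents that add atoms: chlorotrimethylsilane, C[Si](C)(C)Cl
Why: γ-Deprotonation to the extended lithium dienolate and O-silylation gives the silyl ketene acetal diene.

Step 5 (key step)
Reactants: 7 (1R)-1-(benzyloxy)-6-[3-(benzyloxy)phenyl]-1-[(4S)-2,2-dimethyl-1,3-dioxolan-4-yl]hex-3-yn-2-one; 9 Brassard's diene
Product: 11 (2R)-2-(benzyloxy)-1-{2-[2-(3-(benzyloxy)phenyl)ethyl]-6-hydroxy-4-methoxyphenyl}-2-[(4S)-2,2-dimethyl-1,3-dioxolan-4-yl]ethan-1-one, via cyclohexadiene cycloadduct 10 (not isolated)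
Conditions: 9 (2.5 equiv), toluene, 110 °C (sealed); then silica gel, wet CH2Cl2, 23 °C
Reagents that add atoms: none
Why: Normal-demand Diels–Alder cycloaddition in which the nucleophilic CH2 terminus of the diene bonds to the β-alkynyl carbon, so that after loss of MeOH and desilylation ring A carries OH ortho and OMe para to the acyl carbon and the phenethyl arm on the other ortho carbon; no stereocentre is formed and the α-alkoxy centre is not exposed to base.

Step 6
Reactants: 11 (2R)-2-(benzyloxy)-1-{2-[2-(3-(benzyloxy)phenyl)ethyl]-6-hydroxy-4-methoxyphenyl}-2-[(4S)-2,2-dimethyl-1,3-dioxolan-4-yl]ethan-1-one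
Product: 14 2-{(2S)-2-(benzyloxy)-2-[(4S)-2,2-dimethyl-1,3-dioxolan-4-yl]ethyl}-3-{2-[3-(benzyloxy)phenyl]ethyl}-5-methoxyphenol, via aryl ethyl carbonate 12 (not isolated), via ortho-quinone methide 13 (not isolated)
Conditions: ClCO2Et, Et3N, THF, 0 °C; then NaBH4, H2O, 0 → 23 °C
Reagents that add atoms: none
Why: Carbonate-assisted borohydride deoxygenation of an o-hydroxyaryl ketone: ketone reduction, carbonate transfer and elimination give the o-quinone methide, which takes up hydride at C4, so the adjacent stereocentre keeps its geometry (its descriptor changes from R to S only through CIP ranking).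

Step 7
Reactants: 14 2-{(2S)-2-(benzyloxy)-2-[(4S)-2,2-dimethyl-1,3-dioxolan-4-yl]ethyl}-3-{2-[3-(benzyloxy)phenyl]ethyl}-5-methoxyphenol
Product: 16 (3S)-3-(benzyloxy)-5-{2-[3-(benzyloxy)phenyl]ethyl}-7-methoxy-3,4-dihydro-2H-chromen-2-ol (both C2 epimers), via diol 15 (not isolated)
Conditions: AcOH/H2O 4:1, 40 °C; evaporate; then NaIO4, THF/pH 7 buffer, 0 °C
Reagents that add atoms: none
Why: Acetal hydrolysis followed by Malaprade glycol cleavage gives the α-benzyloxy aldehyde, which is trapped at once by the ortho phenol as the six-membered lactol, so C3 is not epimerised.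

Step 8
Reactants: 16 (3S)-3-(benzyloxy)-5-{2-[3-(benzyloxy)phenyl]ethyl}-7-methoxy-3,4-dihydro-2H-chromen-2-ol; 17 2,6-dimethoxyphenol
Product: 18 4-[(2R,3S)-3-(benzyloxy)-5-{2-[3-(benzyloxy)phenyl]ethyl}-7-methoxy-3,4-dihydro-2H-chromen-2-yl]-2,6-dimethoxyphenol
Conditions: 17 (3 equiv), BF3·OEt2 (20 mol %), 4 Å MS, CH2Cl2, −20 → 23 °C
Reagents that add atoms: none
Why: Friedel–Crafts C-arylation of the lactol-derived oxocarbenium ion at the free para position of the phenol; C2 is set by the C3 stereocentre, since reversible C2–O1 ionisation of the 2-(4-hydroxyaryl)chroman equilibrates to the diequatorial 2,3-trans isomer (about 4:1 expected; minor cis isomer removed by chromatography).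

Step 9
Reactants: 18 4-[(2R,3S)-3-(benzyloxy)-5-{2-[3-(benzyloxy)phenyl]ethyl}-7-methoxy-3,4-dihydro-2H-chromen-2-yl]-2,6-dimethoxyphenol
Product: 19 (2R,3S)-2-(4-hydroxy-3,5-dimethoxyphenyl)-5-[2-(3-hydroxyphenyl)ethyl]-7-methoxy-3,4-dihydro-2H-chromen-3-ol
Conditions: H2 (1 atm), Pd(OH)2/C, EtOAc/MeOH, 23 °C
Reagents that add atoms: none
Why: Catalytic hydrogenolysis removes both benzyl ethers under neutral conditions that leave the flavan C2–O bond and both stereocentres intact.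

**Compound list**
1 | 1-(benzyloxy)-3-(bromomethyl)benzene | BrCc1cccc(OCc2ccccc2)c1 | starting material
2 | trimethyl(prop-1-yn-1-yl)silane | CC#C[Si](C)(C)C | starting material
3 | {4-[3-(benzyloxy)phenyl]but-1-yn-1-yl}trimethylsilane | C[Si](C)(C)C#CCCc1cccc(OCc2ccccc2)c1 | intermediate
4 | 1-(benzyloxy)-3-(but-3-yn-1-yl)benzene | C#CCCc1cccc(OCc2ccccc2)c1 | intermediate
5 | methyl (2R)-2-[(4S)-2,2-dimethyl-1,3-dioxolan-4-yl]-2-hydroxyacetate (methyl 3,4-O-isopropylidene-L-threonate) | COC(=O)[C@H](O)[C@@H]1COC(C)(C)O1 | starting material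
6 | methyl (2R)-2-(benzyloxy)-2-[(4S)-2,2-dimethyl-1,3-dioxolan-4-yl]acetate | COC(=O)[C@H](OCc1ccccc1)[C@@H]1COC(C)(C)O1 | intermediate
7 | (1R)-1-(benzyloxy)-6-[3-(benzyloxy)phenyl]-1-[(4S)-2,2-dimethyl-1,3-dioxolan-4-yl]hex-3-yn-2-one | O=C(C#CCCc1cccc(OCc2ccccc2)c1)[C@H](OCc1ccccc1)[C@@H]1COC(C)(C)O1 | intermediate
8 | methyl (2E)-3-methoxybut-2-enoate | CO/C(C)=C/C(=O)OC | starting material
9 | [(1,3-dimethoxybuta-1,3-dien-1-yl)oxy]trimethylsilane (Brassard's diene) | C=C(OC)C=C(OC)O[Si](C)(C)C | intermediate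
10 | (2R)-2-(benzyloxy)-1-{2-[2-(3-(benzyloxy)phenyl)ethyl]-4,6-dimethoxy-6-[(trimethylsilyl)oxy]cyclohexa-1,4-dien-1-yl}-2-[(4S)-2,2-dimethyl-1,3-dioxolan-4-yl]ethan-1-one (C6 epimers) | COC1=CC(OC)(O[Si](C)(C)C)C(C(=O)[C@H](OCc2ccccc2)[C@@H]2COC(C)(C)O2)=C(CCc2cccc(OCc3ccccc3)c2)C1 | intermediate
11 | (2R)-2-(benzyloxy)-1-{2-[2-(3-(benzyloxy)phenyl)ethyl]-6-hydroxy-4-methoxyphenyl}-2-[(4S)-2,2-dimethyl-1,3-dioxolan-4-yl]ethan-1-one | COc1cc(O)c(C(=O)[C@H](OCc2ccccc2)[C@@H]2COC(C)(C)O2)c(CCc2cccc(OCc3ccccc3)c2)c1 | intermediate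
12 | 2-{(2R)-2-(benzyloxy)-2-[(4S)-2,2-dimethyl-1,3-dioxolan-4-yl]acetyl}-3-{2-[3-(benzyloxy)phenyl]ethyl}-5-methoxyphenyl ethyl carbonate | COc1cc(OC(=O)OCC)c(C(=O)[C@H](OCc2ccccc2)[C@@H]2COC(C)(C)O2)c(CCc2cccc(OCc3ccccc3)c2)c1 | intermediate
13 | 6-{(2S)-2-(benzyloxy)-2-[(4S)-2,2-dimethyl-1,3-dioxolan-4-yl]ethylidene}-5-{2-[3-(benzyloxy)phenyl]ethyl}-3-methoxycyclohexa-2,4-dien-1-one | COC1=CC(=O)C(=C[C@H](OCc2ccccc2)[C@@H]2COC(C)(C)O2)C(CCc2cccc(OCc3ccccc3)c2)=C1 | intermediate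
14 | 2-{(2S)-2-(benzyloxy)-2-[(4S)-2,2-dimethyl-1,3-dioxolan-4-yl]ethyl}-3-{2-[3-(benzyloxy)phenyl]ethyl}-5-methoxyphenol | COc1cc(O)c(C[C@H](OCc2ccccc2)[C@@H]2COC(C)(C)O2)c(CCc2cccc(OCc3ccccc3)c2)c1 | intermediate
15 | (2S,3S)-3-(benzyloxy)-4-{2-[2-(3-(benzyloxy)phenyl)ethyl]-6-hydroxy-4-methoxyphenyl}butane-1,2-diol | COc1cc(O)c(C[C@H](OCc2ccccc2)[C@@H](O)CO)c(CCc2cccc(OCc3ccccc3)c2)c1 | intermediate
16 | (3S)-3-(benzyloxy)-5-{2-[3-(benzyloxy)phenyl]ethyl}-7-methoxy-3,4-dihydro-2H-chromen-2-ol (both C2 epimers) | COc1cc(CCc2cccc(OCc3ccccc3)c2)c2c(c1)OC(O)[C@@H](OCc1ccccc1)C2 | intermediate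
17 | 2,6-dimethoxyphenol | COc1cccc(OC)c1O | starting material
18 | 4-[(2R,3S)-3-(benzyloxy)-5-{2-[3-(benzyloxy)phenyl]ethyl}-7-methoxy-3,4-dihydro-2H-chromen-2-yl]-2,6-dimethoxyphenol | COc1cc(CCc2cccc(OCc3ccccc3)c2)c2c(c1)O[C@H](c1cc(OC)c(O)c(OC)c1)[C@@H](OCc1ccccc1)C2 | intermediate
19 | (2R,3S)-2-(4-hydroxy-3,5-dimethoxyphenyl)-5-[2-(3-hydroxyphenyl)ethyl]-7-methoxy-3,4-dihydro-2H-chromen-3-ol (CNP0118545.1) | COc1cc(CCc2cccc(O)c2)c2c(c1)O[C@H](c1cc(OC)c(O)c(OC)c1)[C@@H](O)C2 | target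

**Step count**
Total steps: 9.
Longest linear sequence: 7 (steps 2, 3, 5, 6, 7, 8, 9 from 5; equally steps 1, 3, 5, 6, 7, 8, 9 from 1).

**Three steps most likely to fail**

Step 5. The β-alkyl ynone may react sluggishly, stop at open-chain Michael adducts, or aromatise partly with loss of the silyloxy instead of the methoxy group. Fallback, setting out from 7 and coming back at 11: 7 is combined with commercial Chan's diene [1-methoxy-1,3-bis(trimethylsilyloxy)buta-1,3-diene] under TMSOTf catalysis at −78 °C, so that ring A is assembled stepwise (Mukaiyama–Michael addition, then ring closure) through the bis(silyloxy)cyclohexadiene adduct F1. On acidic work-up F1 aromatises to the resorcinol ketone F2. The 7-oxygen is then differentiated separately: the free, non-hydrogen-bonded para-hydroxyl of F2 is methylated selectively (MeI, K2CO3, acetone) while the chelated ortho-hydroxyl stays untouched, which gives 11.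

Step 6. Carbonate transfer on the hindered, di-ortho-substituted ketone may be slow, and the o-quinone methide can tautomerise to an enol ether or dimerise before hydride capture. Fallback, setting out from 11 and coming back at 15: the ketone is reduced with NaBH4 in MeOH to the benzylic alcohol F3 (carbinol epimers). F3 is then deoxygenated by ionic hydrogenation (Et3SiH, TFA, CH2Cl2, 0 °C) through the benzylic cation stabilised by the ortho-hydroxy and para-methoxy groups. Aqueous TFA work-up removes the acetonide at the same time, so diol 15 is obtained and enters the periodate stage of step 7.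

Step 8. The electron-rich ring A can compete as nucleophile (oligomers), a second arylation of the open benzylic cation is possible, and the trans:cis ratio rests on equilibration only. Fallback, setting out from 16 and coming back at 19: [4-(benzyloxy)-3,5-dimethoxyphenyl]magnesium bromide F4 (from the commercial aryl bromide and Mg, 3 equiv, THF, 0 °C) adds to the ring-opened aldehyde form of 16 under Cram-chelate control by the α-benzyloxy group, giving the syn carbinol F5. Intramolecular Mitsunobu etherification (PPh3, DIAD, THF, 0 °C) then closes the pyran ring with inversion at the benzylic carbon to the 2,3-trans tri-O-benzyl flavan F6. Hydrogenolysis (H2, Pd(OH)2/C) of F6 gives 19 directly.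

**Further compounds**
F1 | step 5 | (2R)-2-(benzyloxy)-1-{2-[2-(3-(benzyloxy)phenyl)ethyl]-6-methoxy-4,6-bis[(trimethylsilyl)oxy]cyclohexa-1,4-dien-1-yl}-2-[(4S)-2,2-dimethyl-1,3-dioxolan-4-yl]ethan-1-one | COC1(O[Si](C)(C)C)C=C(O[Si](C)(C)C)CC(CCc2cccc(OCc3ccccc3)c2)=C1C(=O)[C@H](OCc1ccccc1)[C@@H]1COC(C)(C)O1
F2 | step 5 | (2R)-2-(benzyloxy)-1-{2-[2-(3-(benzyloxy)phenyl)ethyl]-4,6-dihydroxyphenyl}-2-[(4S)-2,2-dimethyl-1,3-dioxolan-4-yl]ethan-1-one | Oc1cc(O)c(C(=O)[C@H](OCc2ccccc2)[C@@H]2COC(C)(C)O2)c(CCc2cccc(OCc3ccccc3)c2)c1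
F3 | step 6 | (2S)-2-(benzyloxy)-1-{2-[2-(3-(benzyloxy)phenyl)ethyl]-6-hydroxy-4-methoxyphenyl}-2-[(4S)-2,2-dimethyl-1,3-dioxolan-4-yl]ethan-1-ol (C1 epimers) | COc1cc(O)c(C(O)[C@H](OCc2ccccc2)[C@@H]2COC(C)(C)O2)c(CCc2cccc(OCc3ccccc3)c2)c1
F4 | step 8 | [4-(benzyloxy)-3,5-dimethoxyphenyl]magnesium bromide | COc1cc([Mg]Br)cc(OC)c1OCc1ccccc1
F5 | step 8 | (1S,2S)-2-(benzyloxy)-1-[4-(benzyloxy)-3,5-dimethoxyphenyl]-3-{2-[2-(3-(benzyloxy)phenyl)ethyl]-6-hydroxy-4-methoxyphenyl}propan-1-ol | COc1cc(O)c(C[C@H](OCc2ccccc2)[C@@H](O)c2cc(OC)c(OCc3ccccc3)c(OC)c2)c(CCc2cccc(OCc3ccccc3)c2)c1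
F6 | step 8 | (2R,3S)-3-(benzyloxy)-2-[4-(benzyloxy)-3,5-dimethoxyphenyl]-5-{2-[3-(benzyloxy)phenyl]ethyl}-7-methoxy-3,4-dihydro-2H-chromene | COc1cc(CCc2cccc(OCc3ccccc3)c2)c2c(c1)O[C@H](c1cc(OC)c(OCc3ccccc3)c(OC)c1)[C@@H](OCc1ccccc1)C2
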